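**Strategy.** Ring C, the cyclobutane, is disconnected across its C2a–C2 and C7a–C1 bonds (cyclobuta[a]indene numbering: C1 = CMe2, C2 = CH–aryl, C2a and C7a = ring-fusion CH, C7 = CH2) into the ring A/B alkene of an indene and a catechol-derived β,β-dimethylstyrene. The key step exploits the C6 phenol of ring A, which sits peri to the C7 methylene of ring B. With C7 carried as a ketone, the precursor is a 7-hydroxyinden-1-one whose hydroxy-ketone pair chelates a chiral scandium Lewis acid. One enantioselective, triplet-sensitised crossed [2+2] photocycloaddition then forms both bonds, the quaternary C1, the cis B/C fusion and all three stereocentres. The ketone is afterwards excised through the same phenol.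

Key step: step 7

Remark (assumption): the ligand enantiomer is taken to be the one that delivers the drawn cycloadduct; both enantiomers of the ligand are equally available.

Step 1
Reactants: 1 5,7-dimethoxyindan-1-one; 2 N-bromosuccinimide
Product: 3 4-bromo-5,7-dimethoxyindan-1-one
Conditions: NBS (1.05 equiv), MeCN, 0 °C to rt, dark
Reagents that add atoms: N-bromosuccinimide, O=C1CCC(=O)N1Br
Why: Electrophilic aromatic bromination should occur at C4, which is ortho to the C5 methoxy and para to the C7 methoxy and less hindered than C6 between the two methoxy groups, while the ketone α-position is left alone in the absence of acid or radical initiator.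

Step 2
Reactants: 3 4-bromo-5,7-dimethoxyindan-1-one
Product: 5 4-bromo-7-hydroxy-5-methoxyindan-1-one, via aryloxydichloroborane 4 (not isolated)
Conditions: BCl3 (1.2 equiv), CH2Cl2, −78 to 0 °C; then H2O
Reagents that add atoms: none
Why: Chelation-directed Lewis acid ether cleavage: BCl3 bridges the ketone oxygen and the peri C7 methoxy, so chloride should dealkylate only that ether and leave the C5 methoxy intact.

Step 3
Reactants: 5 4-bromo-7-hydroxy-5-methoxyindan-1-one; 6 tributyl(3-methylbut-2-en-1-yl)stannane
Product: 7 7-hydroxy-5-methoxy-4-(3-methylbut-2-en-1-yl)indan-1-one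
Conditions: Pd(PPh3)4 (10 mol%), DMF, 100 °C, degassed
Reagents that add atoms: tributyl(3-methylbut-2-en-1-yl)stannane, CCCC[Sn](CCCC)(CCCC)CC=C(C)C
Why: Stille coupling, in which the equilibrating prenyl–palladium intermediate should reductively eliminate at its less hindered primary terminus to give the linear prenyl arene, under neutral conditions that tolerate the free phenol and the enolisable ketone.

Step 4
Reactants: 7 7-hydroxy-5-methoxy-4-(3-methylbut-2-en-1-yl)indan-1-one
Product: 10 7-hydroxy-5-methoxy-4-(3-methylbut-2-en-1-yl)-1H-inden-1-one, via bis-silyl enol ether 8 (not isolated), via silylated indenone 9 (not isolated)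
Conditions: TMSOTf (2.3 equiv), Et3N (3 equiv), CH2Cl2, 0 °C; then Pd(OAc)2 (1.1 equiv), MeCN, rt; then aq. citric acid, THF, 0 °C
Reagents that add atoms: none
Why: Saegusa–Ito dehydrogenation: the only enolisable position (C2) is silylated, the palladium oxa-allyl intermediate should undergo β-hydride elimination to the C2=C3 enone, and the phenol silyl ether is hydrolysed in the acidic wash; 10 is kept cold and dark and used promptly because 2,3-unsubstituted indenones dimerise.

Step 5
Reactants: 11 3,4-dihydroxybenzaldehyde; 12 tert-butyldimethylsilyl chloride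
Product: 13 3,4-bis(tert-butyldimethylsilyloxy)benzaldehyde
Conditions: TBSCl (2.4 equiv), imidazole (5 equiv), DMF, rt
Reagents that add atoms: tert-butyldimethylsilyl chloride, CC(C)(C)[Si](C)(C)Cl
Why: Standard imidazole-promoted silylation of both phenols gives a catechol protection that is non-chelating towards the Lewis acid of step 7 and removable by fluoride without touching the prenyl group.

Step 6
Reactants: 13 3,4-bis(tert-butyldimethylsilyloxy)benzaldehyde; 14 isopropyltriphenylphosphonium iodide
Product: 16 4-(2-methylprop-1-en-1-yl)-1,2-bis(tert-butyldimethylsilyloxy)benzene, via phosphorus ylide 15 (not isolated)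
Conditions: 14 (1.3 equiv), n-BuLi (1.25 equiv), THF, 0 °C; then 13, −78 °C to rt
Reagents that add atoms: isopropyltriphenylphosphonium iodide, CC(C)[P+](c1ccccc1)(c1ccccc1)c1ccccc1.[I-]
Why: Wittig olefination of the aryl aldehyde with the non-stabilised isopropylidene ylide, with no alkene geometry to control because the new terminus carries two methyl groups.

Step 7
Reactants: 10 7-hydroxy-5-methoxy-4-(3-methylbut-2-en-1-yl)-1H-inden-1-one; 16 4-(2-methylprop-1-en-1-yl)-1,2-bis(tert-butyldimethylsilyloxy)benzene
Product: 17 (2S,2aS,7aS)-2-[3,4-bis(tert-butyldimethylsilyloxy)phenyl]-6-hydroxy-4-methoxy-1,1-dimethyl-3-(3-methylbut-2-en-1-yl)-1,2,2a,7a-tetrahydro-7H-cyclobuta[a]inden-7-one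
Conditions: 16 (5 equiv), Sc(OTf)3 (10 mol%), t-Bu-PyBox (15 mol%, the enantiomer that gives the (2S,2aS,7aS) product), Ru(bpy)3(PF6)2 (2.5 mol%), i-PrOAc/MeCN 3:1, degassed, blue LEDs (ca. 455 nm), −20 °C
Reagents that add atoms: none
Why: Proposed new method: the C7 hydroxyl and C1 carbonyl of 10 chelate the Sc(OTf)3–PyBox complex, which should lower the enone triplet energy so that excited Ru(bpy)3(PF6)2 sensitises only the bound enone; its electrophilic α-carbon (future C7a) adds to the CMe2 terminus of 16, and the resulting bis-benzylic triplet 1,4-diradical undergoes intersystem crossing and closes the C2a–C2 bond. The closest known reaction type is the chiral-Lewis-acid-catalysed, triplet-sensitised crossed [2+2] photocycloaddition of 2'-hydroxychalcones with styrenes, supported by the long-known racemic photocycloaddition of indenones and cycloalkenones to alkenes as substituted as tetramethylethylene; new is the cyclic chelating enone combined with a β,β-dimethylstyrene. Only the cyclobutane (ring C) is closed, by an intermolecular stepwise [2+2] whose second bond forms by recombination of the 1,4-diradical. C7a is set in the first bond formation on the enone face left open by the tert-butyl groups of the ligand, C2a follows because the ring B alkene can only give a cis four/five fusion, and C2 is set at ring closure, where the freely rotating benzylic radical should place the aryl group exo and trans to ring A. The step needs the C7a–CMe2/C2a–CHAr regiochemistry and cross- over homo-coupling: the first should be secured by formation of the benzylic rather than the tertiary radical, the second by the excess of 16, which is not sensitised, has no E/Z isomers and is too hindered to dimerise, while the non-conjugated prenyl alkene of 10 is the poorer radical acceptor.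

Step 8
Reactants: 17 (2S,2aS,7aS)-2-[3,4-bis(tert-butyldimethylsilyloxy)phenyl]-6-hydroxy-4-methoxy-1,1-dimethyl-3-(3-methylbut-2-en-1-yl)-1,2,2a,7a-tetrahydro-7H-cyclobuta[a]inden-7-one
Product: 20 (2S,2aR,7aS)-2-[3,4-bis(tert-butyldimethylsilyloxy)phenyl]-4-methoxy-1,1-dimethyl-3-(3-methylbut-2-en-1-yl)-2,2a,7,7a-tetrahydro-1H-cyclobuta[a]inden-6-ol, via aryl ethyl carbonate 18 (not isolated), via ortho-quinone methide 19 (not isolated)
Conditions: ClCO2Et (1.2 equiv), Et3N (1.5 equiv), THF, 0 °C; then NaBH4 (5 equiv), H2O/THF, 0 °C to rt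
Reagents that add atoms: none
Why: Reductive deoxygenation of an ortho-hydroxyaryl ketone through its carbonate: borohydride reduces the ketone, the carbonate migrates to the benzylic alkoxide and is expelled to give ortho-quinone methide 19, which takes up a second hydride at C7 under basic, acid-free conditions that should spare the prenyl alkene, the cyclobutane and the stereocentres (the C2a descriptor changes only through CIP priorities).

Step 9
Reactants: 20 (2S,2aR,7aS)-2-[3,4-bis(tert-butyldimethylsilyloxy)phenyl]-4-methoxy-1,1-dimethyl-3-(3-methylbut-2-en-1-yl)-2,2a,7,7a-tetrahydro-1H-cyclobuta[a]inden-6-ol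
Product: 21 4-[(2S,2aR,7aS)-6-hydroxy-4-methoxy-1,1-dimethyl-3-(3-methylbut-2-en-1-yl)-2,2a,7,7a-tetrahydro-1H-cyclobuta[a]inden-2-yl]benzene-1,2-diol
Conditions: TBAF (2.5 equiv), AcOH (2.5 equiv), THF, 0 °C, argon
Reagents that add atoms: none
Why: Fluoride cleavage of the two aryl silyl ethers, buffered with acetic acid so that the liberated catechol is not air-oxidised, leaves the methyl ether, the prenyl alkene and the cyclobutane untouched.

**Compound list**

1 | 5,7-dimethoxyindan-1-one | COc1cc(OC)c2C(=O)CCc2c1 | starting material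
2 | N-bromosuccinimide | O=C1CCC(=O)N1Br | starting material
3 | 4-bromo-5,7-dimethoxyindan-1-one | COc1cc(OC)c2C(=O)CCc2c1Br | intermediate
4 | (4-bromo-5-methoxy-1-oxoindan-7-yl)oxydichloroborane | COc1cc(OB(Cl)Cl)c2C(=O)CCc2c1Br | intermediate (not isolated)
5 | 4-bromo-7-hydroxy-5-methoxyindan-1-one | COc1cc(O)c2C(=O)CCc2c1Br | intermediate
6 | tributyl(3-methylbut-2-en-1-yl)stannane | CCCC[Sn](CCCC)(CCCC)CC=C(C)C | starting material
7 | 7-hydroxy-5-methoxy-4-(3-methylbut-2-en-1-yl)indan-1-one | COc1cc(O)c2C(=O)CCc2c1CC=C(C)C | intermediate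
8 | 6-methoxy-7-(3-methylbut-2-en-1-yl)-3,4-bis(trimethylsilyloxy)-1H-indene | COc1cc(O[Si](C)(C)C)c2C(O[Si](C)(C)C)=CCc2c1CC=C(C)C | intermediate (not isolated)
9 | 5-methoxy-4-(3-methylbut-2-en-1-yl)-7-(trimethylsilyloxy)-1H-inden-1-one | COc1cc(O[Si](C)(C)C)c2C(=O)C=Cc2c1CC=C(C)C | intermediate (not isolated)
10 | 7-hydroxy-5-methoxy-4-(3-methylbut-2-en-1-yl)-1H-inden-1-one | COc1cc(O)c2C(=O)C=Cc2c1CC=C(C)C | intermediate
11 | 3,4-dihydroxybenzaldehyde | O=Cc1ccc(O)c(O)c1 | starting material
12 | tert-butyldimethylsilyl chloride | CC(C)(C)[Si](C)(C)Cl | starting material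
13 | 3,4-bis(tert-butyldimethylsilyloxy)benzaldehyde | O=Cc1ccc(O[Si](C)(C)C(C)(C)C)c(O[Si](C)(C)C(C)(C)C)c1 | intermediate
14 | isopropyltriphenylphosphonium iodide | CC(C)[P+](c1ccccc1)(c1ccccc1)c1ccccc1.[I-] | starting material
15 | isopropylidenetriphenylphosphorane | CC(C)=P(c1ccccc1)(c1ccccc1)c1ccccc1 | intermediate (not isolated)
16 | 4-(2-methylprop-1-en-1-yl)-1,2-bis(tert-butyldimethylsilyloxy)benzene | CC(C)=Cc1ccc(O[Si](C)(C)C(C)(C)C)c(O[Si](C)(C)C(C)(C)C)c1 | intermediate
17 | (2S,2aS,7aS)-2-[3,4-bis(tert-butyldimethylsilyloxy)phenyl]-6-hydroxy-4-methoxy-1,1-dimethyl-3-(3-methylbut-2-en-1-yl)-1,2,2a,7a-tetrahydro-7H-cyclobuta[a]inden-7-one | COc1cc(O)c2c(c1CC=C(C)C)[C@@H]1[C@H](C2=O)C(C)(C)[C@H]1c1ccc(O[Si](C)(C)C(C)(C)C)c(O[Si](C)(C)C(C)(C)C)c1 | intermediate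
18 | ethyl carbonate of the C6 phenol of 17, stereocentres as in 17 | COc1cc(OC(=O)OCC)c2c(c1CC=C(C)C)[C@@H]1[C@H](C2=O)C(C)(C)[C@H]1c1ccc(O[Si](C)(C)C(C)(C)C)c(O[Si](C)(C)C(C)(C)C)c1 | intermediate (not isolated)
19 | ortho-quinone methide (C6=O, C6a=C7H, C2b=C3, C4=C5), stereocentres as in 17: 2-[3,4-bis(tert-butyldimethylsilyloxy)phenyl]-4-methoxy-1,1-dimethyl-3-(3-methylbut-2-en-1-yl)-1,2,2a,7a-tetrahydro-6H-cyclobuta[a]inden-6-one | COC1=CC(=O)C2C(=C1CC=C(C)C)[C@@H]1[C@H](C=2)C(C)(C)[C@H]1c1ccc(O[Si](C)(C)C(C)(C)C)c(O[Si](C)(C)C(C)(C)C)c1 | intermediate (not isolated)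
20 | (2S,2aR,7aS)-2-[3,4-bis(tert-butyldimethylsilyloxy)phenyl]-4-methoxy-1,1-dimethyl-3-(3-methylbut-2-en-1-yl)-2,2a,7,7a-tetrahydro-1H-cyclobuta[a]inden-6-ol | COc1cc(O)c2c(c1CC=C(C)C)[C@@H]1[C@H](C2)C(C)(C)[C@H]1c1ccc(O[Si](C)(C)C(C)(C)C)c(O[Si](C)(C)C(C)(C)C)c1 | intermediate
21 | 4-[(2S,2aR,7aS)-6-hydroxy-4-methoxy-1,1-dimethyl-3-(3-methylbut-2-en-1-yl)-2,2a,7,7a-tetrahydro-1H-cyclobuta[a]inden-2-yl]benzene-1,2-diol | COc1cc(O)c2c(c1CC=C(C)C)[C@@H]1[C@H](C2)C(C)(C)[C@H]1c1ccc(O)c(O)c1 | target

**Total step count:** 9
**Longest linear sequence:** 7 steps (steps 1–4, then 7–9)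

**Steps most likely to fail**

Step 7 (key step, proposed new method). Unbound indenone may absorb light directly and react without the chiral Lewis acid, eroding enantioselectivity. Turnover may also stall because the hydroxy-ketone product still chelates scandium. The fallback sets out from 10 and 16 and relies only on the known direct [2+2] photocycloaddition of indenones to alkenes. Irradiation at about 420 nm in CH2Cl2 at −40 °C without Lewis acid, ligand or sensitiser should give the racemic cycloadduct, that is 17 together with its mirror image, the (2R,2aR,7aR)-cycloadduct F1. Preparative chromatography on a chiral stationary phase removes F1, and the route is rejoined at 17.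

Step 8. The ortho-quinone methide has to form within the five-membered ring B, so carbonate migration and elimination may be slow and the reduction may stop at the benzylic alcohol. The fallback sets out from 17. Condensation with p-toluenesulfonohydrazide (EtOH, cat. AcOH, 60 °C) should give the tosylhydrazone F2. Reduction with catecholborane (CHCl3, 0 °C) followed by NaOAc·3H2O at reflux (Kabalka variant of the Caglioti reduction) expels sulfinate and dinitrogen and delivers the C7 methylene. The route is rejoined at 20.

Step 4. The indenone may dimerise or polymerise in the presence of palladium salts, or the silyl enol ether may be hydrolysed back before dehydrogenation. The fallback sets out from 7. Double deprotonation (lithium diisopropylamide, 2.2 equiv, THF, −78 °C) and trapping with PhSeBr should give the 2-(phenylselanyl)indanone F3. Oxidation with NaIO4 (THF/H2O, 0 °C to rt) triggers selenoxide syn-elimination under metal-free conditions. The route is rejoined at 10.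

**Further compounds**

F1 | step 7 | (2R,2aR,7aR)-2-[3,4-bis(tert-butyldimethylsilyloxy)phenyl]-6-hydroxy-4-methoxy-1,1-dimethyl-3-(3-methylbut-2-en-1-yl)-1,2,2a,7a-tetrahydro-7H-cyclobuta[a]inden-7-one | COc1cc(O)c2c(c1CC=C(C)C)[C@H]1[C@@H](C2=O)C(C)(C)[C@@H]1c1ccc(O[Si](C)(C)C(C)(C)C)c(O[Si](C)(C)C(C)(C)C)c1
F2 | step 8 | p-toluenesulfonylhydrazone of the C7 ketone of 17, stereocentres as in 17 | COc1cc(O)c2c(c1CC=C(C)C)[C@@H]1[C@H](C2=NNS(=O)(=O)c2ccc(C)cc2)C(C)(C)[C@H]1c1ccc(O[Si](C)(C)C(C)(C)C)c(O[Si](C)(C)C(C)(C)C)c1
F3 | step 4 | 7-hydroxy-5-methoxy-4-(3-methylbut-2-en-1-yl)-2-(phenylselanyl)indan-1-one, racemic at C2 | COc1cc(O)c2C(=O)C([Se]c3ccccc3)Cc2c1CC=C(C)C
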